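Per point of L made, how many points of G come with it?

| flask | Z | E | D | Q | remark | time |
|---|---|---|---|---|---|---|
| gamma | 0.065 M | 0.065 M | 0.049 M (fed, over 10 min) | 6.5 mM | run made earlier |  |
| theta | 0.065 M | 0.065 M | 0.20 M (fed, over 10 min) | 6.5 mM | run made earlier |  |
| winter | 0.065 M | 0.065 M | 0.0975 M (fed, over 10 min) | 6.5 mM |  | 25 min |
| dusk | 0.065 M | 0.065 M | 0.0975 M (fed, over 40 min) | 6.5 mM |  | 25 min |

| run | time / min | L / % | G / % | Z / % |
|---|---|---|---|---|
| gamma | 4.00 | 2.1 | 0.8 | 47.1 |
| gamma | 8.00 | 8.5 | 0 | 44.8 |
| gamma | 12.0 | 12.8 | 1.2 | 39.9 |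
| gamma | 15.0 | 17.5 | 1.4 | 41.0 |
| gamma | 20.0 | 23.5 | 1.9 | 38.7 |
| theta | 4.00 | 8.5 | 0 | 45.6 |
| theta | 8.00 | 28.5 | 0 | 34.6 |
| theta | 12.0 | 43.8 | 0.6 | 24.5 |
| theta | 15.0 | 51.3 | 0 | 22.5 |
| theta | 20.0 | 60.2 | 0.9 | 17.0 |

(scatter of a reading: 1 percentage point)

- Q is single-handed; Z and E are mirror images of each other, charged as a racemate, each of them at the stated concentration
- percentages count the whole charge, also what has not yet gone in
- an excess is the difference of the two amounts in percent of their sum
- an excess is below zero if the other one leads

- the flask that ends with the higher excess of L over G in the product, or "neither" when 2 percentage points or less lies between them (winter / dusk / neither)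
- excess of L over G in the product at the end, winter
- excess of L over G in the product at the end, dusk

1. I began with the main step by itself: D and Q act on Z and give L. G is then absent and the excess is 100 %. But L stops at the Z charge, 50.0 % of the whole.

2. I added the passage between Z and E. The theta run calls for it: L read 60.2 % at 20.0 min, above that ceiling. Z then made up 43.7 % of the Z and E left, so I took the two as close. The excess stayed at 100 %, and the ceiling went.

3. I added a path to G as the mirror of the main step: a D at Q meets Z or E. Both paths carry D and Q, so these cancel in the ratio of the two rates. Summed over the gamma and theta readings, G per L read 0.0265. I named this the fork ratio f: points of G per point of L with Z and E equal, the inverse of the selectivity factor. Gamma by itself read 0.0823 and theta 0.00780. Each G reading carries 1 percentage point of scatter, so f is rough. The excess, (1 − f)/(1 + f), fell to 94.8 %.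

4. In my reckoning, any further loss of D or Q thinned both paths alike. The dosing time stands nowhere in f. So I expected 94.8 % in winter and in dusk, and chose neither.

5. The forecast said 92 % for winter and 82 % for dusk, so winter, with G as “a background leak”. There my reckoning differed.

6. Winter gave 97.6 % and dusk 97.7 %, so the answer was neither.

    D + Q + Z → Q + L (k = 6.81 L² mol⁻² s⁻¹)
    D + Q + E → Q + G (k = 0.0766 L² mol⁻² s⁻¹)
    2 D → J (k = 0.00573 L mol⁻¹ s⁻¹)
    Z ⇌ E (k = 0.00607 s⁻¹)
    2 Q ⇌ X, settled at all times (K = 116 L mol⁻¹)

7. Among the Z and E left at the end of dusk, at 25.0 min, E led Z by 2.29 %. I used f once more on a neighbour of dusk charged with 0.17 M of D. The f of 0.0265 holds no D, so it gave that neighbour 94.8 %, the value it gave dusk. The neighbour's L reached 38.0 % against 24.5 % in dusk, and its excess was 97.6 %.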